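The data were generated by integration with made-up constants, noise included.

If a flask can lose Zo by two paths, one going with Zo and the other with its square, then one level of Zo should show which path leads. That was the business of the meeting.

| flask | Zo | temperature | remark | time |
|---|---|---|---|---|
| birch | 0.45 M | 10 °C | run made earlier |  |
| maple | 1.4 M | 21 °C | run made earlier |  |
| noon | 0.30 M | 5 °C |  | 80 min |
| dawn | 1.0 M | 25 °C |  | 80 min |
| midnight | 0.30 M | 25 °C |  | 80 min |
| autumn | 1.0 M | 5 °C |  | 80 min |

| run | time / min | Xo / % |
|---|---|---|
| birch | 10.0 | 8.2 |
| birch | 15.0 | 14.7 |
| birch | 25.0 | 22.9 |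
| birch | 40.0 | 27.5 |
| birch | 60.0 | 32.5 |
| birch | 120 | 41.2 |
| maple | 4.00 | 10.4 |
| maple | 10.0 | 19.9 |
| maple | 20.0 | 19.3 |
| maple | 30.0 | 17.7 |
| maple | 40.0 | 17.0 |
| maple | 60.0 | 14.9 |

(standard deviation of a reading: 1 percentage point)



- all flasks from highest to lowest amount of Xo, in percent of the Zo charged, at 80 min (noon / dawn / midnight / autumn)
- the amount of Xo, in percent of the Zo charged of the flask you put first, at 80 min
- the amount of Xo, in percent of the Zo charged of the flask you put last, at 80 min

A colleague opened by saying that the dilute birch run was still rising at 41.2%, while the concentrated maple run topped out near 19.9%. I replied that this looked like a first-order path to Xo competing with a second-order loss. I therefore proposed the balance level, the Zo concentration at which the two paths use Zo equally fast. Balance over the Zo present is the selectivity factor of the two paths, so the share of Zo going to Xo at any moment is balance over balance plus Zo present, and it rises as Zo falls. Over a charge used up, the share is then balance over charge, times the natural logarithm of one plus charge over balance. Taking the top of maple as that share, though no reading shows its Zo used up, I found by trial a rough 0.105 M. The last birch reading, taken the same way, gave 0.119 M, so I assumed that temperature changes the speed and leaves the split roughly where it was.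

On that assumption, balance as a fraction of the charge is 0.349 for the dilute charge of noon and midnight and 0.105 for the concentrated charge of dawn and autumn. The shares over a charge used up are 47.2% for the dilute charge and 24.7% for the concentrated one.

The colleague objected that maple's Xo fell afterwards, at 0.00579 min⁻¹. I accepted this for the warm flasks, which then keep 66.7% over 70.0 min. That gave midnight 31.5% and dawn 16.4%. For the cold flasks I set autumn at its full share and noon, which I assumed to run at half birch's speed, at birch's 27.5% of 40.0 min. My order was midnight, noon, autumn, dawn.

The forecast, which differs from this order in the last two places, read midnight > noon > dawn > autumn, with 38% and 10%, and added: “The order is uncertain, especially the last two places.”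

The flasks give midnight > noon > autumn > dawn: midnight 35.3%, noon 31.0%, autumn 21.7%, dawn 13.5%.

    2 Zo → Zo2 (k = 0.0992 M⁻¹ min⁻¹, Ea = 69.0 kJ mol⁻¹)
    Zo ⇌ Xo + Xi (K = 0.200 M, k = 0.0614 min⁻¹, Ea = 79.0 kJ mol⁻¹, ΔH = −50.0 kJ mol⁻¹)
    (constants at 25 °C)

Midnight has not come to rest: at 80.0 min, 17.2% of its charge is still Zo and 47.5% is Zo2, counted by the Zo it holds. The same reckoning for its neighbour with 0.51 M of Zo gives 24.3%, and that flask holds 23.9%. Left ten times as long, noon holds 50.8% and autumn 23.9%. Dawn sinks to 5.44%, and midnight falls to half of its present Xo, 17.5%.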